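**Retrosynthetic overview**

The strategy rests on the 5-alkylbenzene-1,3-diol ring. Its six carbons are C1 of a C18 hydroxy fatty acid plus five carbons of a triketide, whose sixth carbon (a carboxyl) is lost as CO2 at the end.
Disconnections: Ar–H from Ar–CO2H (a β-resorcylic acid masked as its acetonide); the arene C–C bond by intramolecular aldol of a diketo-dioxinone; the acyl C–C bond by Claisen acylation of a keto-dioxinone dianion.
Chain disconnections: the Z C9=C10 alkene by catalyst-controlled cross-metathesis of two terminal olefins; the carbinol fragment by Grignard opening of (S)-1,2-epoxybutane.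
Ring order: the full chain is built first; the benzene ring, the only ring of the target, is closed last (step 7), and the temporary dioxinone ring is opened in step 8.

Key step: step 7

Remark on the chemistry: compounds 1, 2, 6 and 9 are taken as purchased (1 enantiopure). The carbinol is carried as its tert-butyldimethylsilyl ether from step 2 to step 9, because a free hydroxyl would compete for the acyl imidazole in step 6.

**Route**

Step 1
Reactants: 1 (S)-1,2-epoxybutane; 2 6-bromo-1-hexene
Product: 4 (S)-dec-9-en-3-ol, via hex-5-enylmagnesium bromide 3 (not isolated)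
Conditions: 2, Mg, THF, rt to 40 °C; then 1, CuBr·SMe2 (10 mol%), THF, −30 to 0 °C; sat. aq NH4Cl
Reagents that add atoms: none
Why: Magnesium insertion gives the primary Grignard reagent, and its copper-catalysed SN2 opening of the terminal epoxide takes place at the unsubstituted CH2, so the C–O bond of the stereocenter is never broken and the carbinol stays S.

Step 2
Reactants: 4 (S)-dec-9-en-3-ol
Product: 5 (S)-tert-butyl(dec-9-en-3-yloxy)dimethylsilane
Conditions: TBSCl, imidazole, DMF, rt
Reagents that add atoms: tert-butyldimethylsilyl chloride, CC(C)(C)[Si](C)(C)Cl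
Why: Imidazole-promoted silylation of a secondary alcohol is routine and gives a silyl ether that should withstand the metathesis, hydroxide, amide-base and amine conditions that follow.

Step 3
Reactants: 5 (S)-tert-butyl(dec-9-en-3-yloxy)dimethylsilane; 6 methyl dec-9-enoate
Product: 7 methyl (9Z,16S)-16-[(tert-butyldimethylsilyl)oxy]octadec-9-enoate
Conditions: 6 (3 equiv), Ru(NO3)(=CH-C6H4-2-OiPr)(C,C-chelating 1-adamantyl-3-mesitylimidazolin-2-ylidene), C32H41N3O4Ru (3 mol%), THF, 35 °C, static vacuum
Reagents that add atoms: none
Why: Z-selective olefin cross-metathesis, in which the cyclometalated ruthenium catalyst forces both substituents of the side-bound ruthenacyclobutane away from the N-mesityl group so that cycloreversion releases the cis alkene; loss of ethylene drives the reaction and the excess of cheap ester 6 limits homodimerization of 5.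

Step 4
Reactants: 7 methyl (9Z,16S)-16-[(tert-butyldimethylsilyl)oxy]octadec-9-enoate
Product: 8 (9Z,16S)-16-[(tert-butyldimethylsilyl)oxy]octadec-9-enoic acid
Conditions: LiOH·H2O, THF/MeOH/H2O, rt; then 1 M HCl to pH 4, 0 °C
Reagents that add atoms: lithium hydroxide, [Li+].[OH-]
Why: Saponification of an unhindered methyl ester should proceed at room temperature without touching the secondary silyl ether or the isolated Z alkene.

Step 5
Reactants: 9 2,2,6-trimethyl-4H-1,3-dioxin-4-one
Product: 10 2,2-dimethyl-6-(2-oxopropyl)-4H-1,3-dioxin-4-one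
Conditions: LiN(SiMe3)2, THF, −78 °C; AcCl (0.5 equiv relative to dienolate), −78 to 0 °C; 1 M HCl
Reagents that add atoms: acetyl chloride, CC(=O)Cl
Why: Deprotonation of the 6-methyl group gives the lithium dienolate, which is C-acylated at that carbon by acetyl chloride (vinylogous Claisen-type acylation); a second equivalent of dienolate is supplied because the product is more acidic than 9.

Step 6
Reactants: 8 (9Z,16S)-16-[(tert-butyldimethylsilyl)oxy]octadec-9-enoic acid; 10 2,2-dimethyl-6-(2-oxopropyl)-4H-1,3-dioxin-4-one
Product: 12 6-[(12Z,19S)-19-[(tert-butyldimethylsilyl)oxy]-2,4-dioxohenicos-12-en-1-yl]-2,2-dimethyl-4H-1,3-dioxin-4-one, via acyl imidazole 11 (not isolated)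
Conditions: 8, CDI, THF, rt; separately 10 (3 equiv), LiN(iPr)2 (6 equiv), THF, −78 °C; add solution of 11, −78 to −40 °C; 1 M HCl, 0 °C
Reagents that add atoms: none
Why: Carbonyldiimidazole turns the acid into its acyl imidazole, and the dianion of 10 reacts at its terminal, more nucleophilic carbon in a crossed Claisen condensation (dianion acylation of the Huckin–Weiler type); the excess dianion covers the liberated imidazole and the acidic product, which is protected from a second acylation as its enolate.

Step 7
Reactants: 12 6-[(12Z,19S)-19-[(tert-butyldimethylsilyl)oxy]-2,4-dioxohenicos-12-en-1-yl]-2,2-dimethyl-4H-1,3-dioxin-4-one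
Product: 13 5-[(8Z,15S)-15-[(tert-butyldimethylsilyl)oxy]heptadec-8-en-1-yl]-7-hydroxy-2,2-dimethyl-4H-benzo[d][1,3]dioxin-4-one
Conditions: Et3N, CH2Cl2, rt
Reagents that add atoms: none
Why: Triethylamine removes a proton from the CH2 between the dioxinone and the neighbouring ketone, and the resulting dienolate adds through dioxinone C5 to the chain-bearing ketone carbon (the former C1 of acid 8) in an intramolecular aldol reaction; the aldol loses water and the remaining ring ketone enolizes, so the benzene ring forms without any oxidant. The closest known reaction type is the base-mediated cycloaromatization of 3,5-diketo-dioxinones to acetonide-protected β-resorcylates, the laboratory counterpart of the polyketide aldol cyclization. The one ring closed is the six-membered carbocycle (dioxinone C5 and C6 plus the four chain carbons up to the acyl ketone), formed in a 6-(enolexo)-exo-trig mode. No stereocenter is created, and the S carbinol and the Z alkene are remote from the reacting triketide and meet only an amine base at room temperature. The selectivity required is C–C aldol closure onto the acyl ketone over Claisen-type attack at the carboxyl carbon or O-cyclization to a pyranone; it is secured because the carboxyl carbon is held in the dioxinone ring as a poorly electrophilic enol ester, which leaves the acyl ketone as the only electrophile placed for six-membered closure.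

Step 8
Reactants: 13 5-[(8Z,15S)-15-[(tert-butyldimethylsilyl)oxy]heptadec-8-en-1-yl]-7-hydroxy-2,2-dimethyl-4H-benzo[d][1,3]dioxin-4-one
Product: 15 5-[(8Z,15S)-15-[(tert-butyldimethylsilyl)oxy]heptadec-8-en-1-yl]benzene-1,3-diol, via free resorcylic acid 14 (not isolated)
Conditions: KOH, DMSO/H2O, 80 °C (Ar, degassed); then AcOH to pH 5, 100–110 °C
Reagents that add atoms: none
Why: Hydroxide opens the salicylate-type acetonide ester, releasing acetone and the β-resorcylic acid, which at weakly acidic pH should lose CO2 on heating by ipso-protonation of the ring carbon activated by the ortho and para hydroxyls (the olivetolic acid to olivetol type of decarboxylation); any partial silyl loss here is harmless because step 9 removes the group.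

Step 9
Reactants: 15 5-[(8Z,15S)-15-[(tert-butyldimethylsilyl)oxy]heptadec-8-en-1-yl]benzene-1,3-diol
Product: 16 Hansfordiol G, 5-[(8Z,15S)-15-hydroxyheptadec-8-en-1-yl]benzene-1,3-diol
Conditions: HCl (0.1 M) in MeOH, 0 °C to rt
Reagents that add atoms: none
Why: Acid-catalysed methanolysis cleaves the Si–O bond of the secondary silyl ether, so the C–O bond and the S configuration are untouched, and dilute acid at room temperature should not isomerize the Z alkene.

**Compound list**

1 | (S)-1,2-epoxybutane | CC[C@H]1CO1 | starting material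
2 | 6-bromo-1-hexene | C=CCCCCBr | starting material
3 | hex-5-enylmagnesium bromide | C=CCCCC[Mg]Br | intermediate
4 | (S)-dec-9-en-3-ol | CC[C@H](O)CCCCCC=C | intermediate
5 | (S)-tert-butyl(dec-9-en-3-yloxy)dimethylsilane | CC[C@H](O[Si](C)(C)C(C)(C)C)CCCCCC=C | intermediate
6 | methyl dec-9-enoate | C=CCCCCCCCC(=O)OC | starting material
7 | methyl (9Z,16S)-16-[(tert-butyldimethylsilyl)oxy]octadec-9-enoate | CC[C@H](O[Si](C)(C)C(C)(C)C)CCCCC/C=C\CCCCCCCC(=O)OC | intermediate
8 | (9Z,16S)-16-[(tert-butyldimethylsilyl)oxy]octadec-9-enoic acid | CC[C@H](O[Si](C)(C)C(C)(C)C)CCCCC/C=C\CCCCCCCC(=O)O | intermediate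
9 | 2,2,6-trimethyl-4H-1,3-dioxin-4-one | CC1=CC(=O)OC(C)(C)O1 | starting material
10 | 2,2-dimethyl-6-(2-oxopropyl)-4H-1,3-dioxin-4-one | CC(=O)CC1=CC(=O)OC(C)(C)O1 | intermediate
11 | (9Z,16S)-16-[(tert-butyldimethylsilyl)oxy]-1-(1H-imidazol-1-yl)octadec-9-en-1-one (acyl imidazole) | CC[C@H](O[Si](C)(C)C(C)(C)C)CCCCC/C=C\CCCCCCCC(=O)n1ccnc1 | intermediate
12 | 6-[(12Z,19S)-19-[(tert-butyldimethylsilyl)oxy]-2,4-dioxohenicos-12-en-1-yl]-2,2-dimethyl-4H-1,3-dioxin-4-one | CC[C@H](O[Si](C)(C)C(C)(C)C)CCCCC/C=C\CCCCCCCC(=O)CC(=O)CC1=CC(=O)OC(C)(C)O1 | intermediate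
13 | 5-[(8Z,15S)-15-[(tert-butyldimethylsilyl)oxy]heptadec-8-en-1-yl]-7-hydroxy-2,2-dimethyl-4H-benzo[d][1,3]dioxin-4-one | CC[C@H](O[Si](C)(C)C(C)(C)C)CCCCC/C=C\CCCCCCCc1cc(O)cc2OC(C)(C)OC(=O)c12 | intermediate
14 | 6-[(8Z,15S)-15-[(tert-butyldimethylsilyl)oxy]heptadec-8-en-1-yl]-2,4-dihydroxybenzoic acid | CC[C@H](O[Si](C)(C)C(C)(C)C)CCCCC/C=C\CCCCCCCc1cc(O)cc(O)c1C(=O)O | intermediate
15 | 5-[(8Z,15S)-15-[(tert-butyldimethylsilyl)oxy]heptadec-8-en-1-yl]benzene-1,3-diol | CC[C@H](O[Si](C)(C)C(C)(C)C)CCCCC/C=C\CCCCCCCc1cc(O)cc(O)c1 | intermediate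
16 | Hansfordiol G, 5-[(8Z,15S)-15-hydroxyheptadec-8-en-1-yl]benzene-1,3-diol | CC[C@H](O)CCCCC/C=C\CCCCCCCc1cc(O)cc(O)c1 | target

**Step count**

Total: 9 steps. Longest linear sequence: 8 steps (steps 1, 2, 3, 4, 6, 7, 8, 9); step 5 is a one-step branch.

**Steps most likely to fail**

Step 3 (cross-metathesis). Statistical homodimerization may consume 5, secondary metathesis at high conversion may erode the cis geometry, and the trans isomer may be hard to remove. The fallback sets out from 5 and comes back at 7. Ozonolysis of 5 (O3, CH2Cl2, −78 °C; PPh3) should give (S)-7-[(tert-butyldimethylsilyl)oxy]nonanal F1. Bought methyl 9-bromononanoate and PPh3 (MeCN, reflux) should give (9-methoxy-9-oxononyl)triphenylphosphonium bromide F2. The ylide from F2 (NaN(SiMe3)2, THF, −78 °C) should react with F1 in a lithium-free, kinetically controlled Wittig olefination, which is cis-selective for non-stabilized ylides, to give 7.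

Step 6 (dianion Claisen). Proton transfer from the α-CH2 of the acyl imidazole or from the product may quench the dianion, and O-acylation or double acylation may compete. The fallback sets out from 7 and comes back at 12. Reduction of 7 (iBu2AlH, CH2Cl2, −78 °C) should give (9Z,16S)-16-[(tert-butyldimethylsilyl)oxy]octadec-9-enal F3. Aldol addition of the dianion of 10 (LiN(iPr)2, THF, −78 °C) to this more electrophilic partner should give 6-[(12Z,19S)-19-[(tert-butyldimethylsilyl)oxy]-4-hydroxy-2-oxohenicos-12-en-1-yl]-2,2-dimethyl-4H-1,3-dioxin-4-one F4 as a mixture of carbinol epimers. Oxidation of the β-hydroxy ketone with Dess–Martin periodinane (NaHCO3, CH2Cl2) should then give 12, removing the new carbinol center.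

Step 8 (hydrolysis and decarboxylation). The phenoxide-deactivated ester may open slowly, decarboxylation may stop short, and the electron-rich resorcinol may oxidize in hot alkali. The fallback sets out from 12 and comes back at 15. Heating 12 with allyl alcohol in toluene at 110 °C (loss of acetone, trapping of the acylketene) should give allyl (15Z,22S)-22-[(tert-butyldimethylsilyl)oxy]-3,5,7-trioxotetracos-15-enoate F5. Aldol cycloaromatization (K2CO3, iPrOH, then AcOH) should give allyl 6-[(8Z,15S)-15-[(tert-butyldimethylsilyl)oxy]heptadec-8-en-1-yl]-2,4-dihydroxybenzoate F6. Deallylation with Pd(PPh3)4 and morpholine in THF should free acid 14 under neutral conditions, and warming in toluene at 100 °C should decarboxylate it to 15.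

Further compounds
F1 | step 3 | (S)-7-[(tert-butyldimethylsilyl)oxy]nonanal | CC[C@H](O[Si](C)(C)C(C)(C)C)CCCCCC=O
F2 | step 3 | (9-methoxy-9-oxononyl)triphenylphosphonium bromide | COC(=O)CCCCCCCC[P+](c1ccccc1)(c1ccccc1)c1ccccc1.[Br-]
F3 | step 6 | (9Z,16S)-16-[(tert-butyldimethylsilyl)oxy]octadec-9-enal | CC[C@H](O[Si](C)(C)C(C)(C)C)CCCCC/C=C\CCCCCCCC=O
F4 | step 6 | 6-[(12Z,19S)-19-[(tert-butyldimethylsilyl)oxy]-4-hydroxy-2-oxohenicos-12-en-1-yl]-2,2-dimethyl-4H-1,3-dioxin-4-one (mixture of carbinol epimers) | CC[C@H](O[Si](C)(C)C(C)(C)C)CCCCC/C=C\CCCCCCCC(O)CC(=O)CC1=CC(=O)OC(C)(C)O1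
F5 | step 8 | allyl (15Z,22S)-22-[(tert-butyldimethylsilyl)oxy]-3,5,7-trioxotetracos-15-enoate | CC[C@H](O[Si](C)(C)C(C)(C)C)CCCCC/C=C\CCCCCCCC(=O)CC(=O)CC(=O)CC(=O)OCC=C
F6 | step 8 | allyl 6-[(8Z,15S)-15-[(tert-butyldimethylsilyl)oxy]heptadec-8-en-1-yl]-2,4-dihydroxybenzoate | CC[C@H](O[Si](C)(C)C(C)(C)C)CCCCC/C=C\CCCCCCCc1cc(O)cc(O)c1C(=O)OCC=C
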